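**Retrosynthetic overview**

1. Target ⇒ global desilylation ⇒ C2–H by BF3·OEt2/Et3SiH reduction of a C2 hemiketal ⇒ C2–aryl bond by adding a ring B aryllithium (already carrying the threo side chain) to a γ-lactone.
2. Lactone: the C3 methyl comes from trans-selective enolate methylation; the ring (O1, C2 as carbonyl, C3, C4, C5) comes from a carbene-catalysed homoenolate annulation of crotonaldehyde with silylated vanillin, which makes C4–C5 and O1–C2.
3. Feature used: in the tetrahydrofuran (O1; C2 with ring B; C3-Me; C4-Me; C5 with phenolic ring A) the C4 methyl and the C5 aryl are cis, which is the arrangement this annulation delivers; C3 and C2 are then set relative to them.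
4. Ring B bromide with side chain (C7 carbinol on ring C, C8 methyl/aryloxy): Mitsunobu of ethyl (S)-lactate with 4-bromo-2-methoxyphenol (inverts C8), Weinreb amide, ring C Grignard, Felkin–Anh reduction (sets C7), silylation.
5. Ring order: only the oxolane ring is built (as the γ-lactone, step 2); rings A, B and C are bought as arenes.

Key step: step 2

Remark: the sense of induction of the aminoindanol-derived triazolium salt for this aldehyde–enal pair cannot be predicted with confidence; the route assumes that one of its two commercial antipodes gives the (4R,5S) lactone and that this antipode is identified in a trial run with each.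

**Route**

Step 1
Reactants: 1 vanillin (4-hydroxy-3-methoxybenzaldehyde)
Product: 2 4-(tert-butyldimethylsilyloxy)-3-methoxybenzaldehyde
Conditions: TBSCl, imidazole, DMF, rt
Reagents that add atoms: tert-butyldimethylsilyl chloride (TBSCl), CC(C)(C)[Si](C)(C)Cl
Why: Imidazole-mediated silylation of a phenol is routine and leaves the aldehyde untouched.

Step 2
Reactants: 2 4-(tert-butyldimethylsilyloxy)-3-methoxybenzaldehyde; 3 (E)-crotonaldehyde
Product: 4 (4R,5S)-5-[4-(tert-butyldimethylsilyloxy)-3-methoxyphenyl]-4-methyldihydrofuran-2(3H)-one (cis lactone)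
Conditions: (5aS,10bR)- or (5aR,10bS)-2-mesityl-5a,10b-dihydro-4H,6H-indeno[2,1-b][1,2,4]triazolo[4,3-d][1,4]oxazin-2-ium chloride (10 mol %, antipode as in the remark), 1,8-diazabicyclo[5.4.0]undec-7-ene (DBU, 15 mol %), THF, rt; 2 in excess, 3 added slowly
Reagents that add atoms: none
Why: The carbene formed from the triazolium salt and DBU adds to the carbonyl of 3, and proton transfer gives the conjugated Breslow intermediate (a homoenolate equivalent) whose β-carbon attacks the aldehyde carbon of 2 to form C4–C5; tautomerisation to the acyl azolium then lets the new alkoxide acylate, forming O1–C2 and releasing the carbene. The closest known reaction is the N-heterocyclic carbene homoenolate annulation of enals with aryl aldehydes, which gives γ-butyrolactones with a preference for the cis isomer. The only ring closed is the lactone (O1, C2, C3, C4, C5), by 5-exo-trig attack of the alkoxide on the acyl azolium carbon. C4 and C5 are both set in the C–C bond-forming event: their cis relationship should come from the compact transition state in which the enaminol hydroxyl is hydrogen-bonded to the aldehyde oxygen, and their absolute sense from the aminoindanol backbone of the catalyst, which blocks one face of the homoenolate. The step needs cross-coupling to win over self-annulation of 3 and benzoin coupling of 2; this is sought by keeping 2 in excess, adding 3 slowly and using an N-mesityl catalyst that favours the homoenolate pathway, while 2 itself cannot form a homoenolate. The electron-rich aldehyde 2 and the β-alkyl enal 3 are a demanding pair for this reaction, so rate and enantioselectivity are the open points.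

Step 3
Reactants: 4 (4R,5S)-5-[4-(tert-butyldimethylsilyloxy)-3-methoxyphenyl]-4-methyldihydrofuran-2(3H)-one
Product: 6 (3R,4R,5S)-5-[4-(tert-butyldimethylsilyloxy)-3-methoxyphenyl]-3,4-dimethyldihydrofuran-2(3H)-one, via lithium enolate 5 (not isolated)
Conditions: LiN(SiMe3)2, THF, −78 °C; MeI, −78 to −40 °C
Reagents that add atoms: iodomethane (MeI), CI
Why: Lactone enolate alkylation, in which MeI should approach the enolate face opposite the C4 methyl and the cis C5 aryl, giving the 3,4-trans lactone without touching C4 or C5.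

Step 4
Reactants: 7 ethyl (S)-lactate; 8 4-bromo-2-methoxyphenol
Product: 9 ethyl (R)-2-(4-bromo-2-methoxyphenoxy)propanoate
Conditions: PPh3, DIAD, THF, 0 °C to rt
Reagents that add atoms: none
Why: Mitsunobu etherification of a secondary α-hydroxy ester with a phenol is an SN2 displacement of the oxyphosphonium and should invert C8 cleanly, so the (S)-lactate gives the (R)-aryl ether.

Step 5
Reactants: 9 ethyl (R)-2-(4-bromo-2-methoxyphenoxy)propanoate
Product: 10 (R)-2-(4-bromo-2-methoxyphenoxy)-N-methoxy-N-methylpropanamide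
Conditions: MeNH(OMe)·HCl, iPrMgCl, THF, −20 °C
Reagents that add atoms: N,O-dimethylhydroxylamine hydrochloride, CNOC.Cl
Why: Weinreb amide formation by aminolysis of the ester with the chloromagnesium amide at low temperature, conditions under which an α-aryloxy ester should keep its configuration and the aryl bromide should not exchange.

Step 6
Reactants: 8 4-bromo-2-methoxyphenol
Product: 11 (4-bromo-2-methoxyphenoxy)(tert-butyl)dimethylsilane
Conditions: TBSCl, imidazole, DMF, rt
Reagents that add atoms: tert-butyldimethylsilyl chloride (TBSCl), CC(C)(C)[Si](C)(C)Cl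
Why: Routine phenol silylation that makes the ring C bromide fit for magnesium insertion.

Step 7
Reactants: 11 (4-bromo-2-methoxyphenoxy)(tert-butyl)dimethylsilane; 10 (R)-2-(4-bromo-2-methoxyphenoxy)-N-methoxy-N-methylpropanamide
Product: 13 (R)-2-(4-bromo-2-methoxyphenoxy)-1-[4-(tert-butyldimethylsilyloxy)-3-methoxyphenyl]propan-1-one, via arylmagnesium bromide 12 (not isolated)
Conditions: Mg, cat. I2, THF, reflux; then 10, THF, 0 °C; aq. NH4Cl
Reagents that add atoms: none
Why: Weinreb ketone synthesis, in which the chelated tetrahedral adduct stops at single addition, the arylmagnesium (unlike an aryllithium) does not exchange with the aryl bromide of 10, and C8 is not touched because the ketone is released only on quench.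

Step 8
Reactants: 13 (R)-2-(4-bromo-2-methoxyphenoxy)-1-[4-(tert-butyldimethylsilyloxy)-3-methoxyphenyl]propan-1-one
Product: 14 (1R,2R)-2-(4-bromo-2-methoxyphenoxy)-1-[4-(tert-butyldimethylsilyloxy)-3-methoxyphenyl]propan-1-ol (threo)
Conditions: K[HB(sBu)3] (K-Selectride), THF, −78 °C; aq. NH4Cl
Reagents that add atoms: none
Why: Felkin–Anh controlled ketone reduction, in which the bulky hydride with a poorly chelating potassium counter-ion should attack anti to the C8 aryloxy group and past the C8 hydrogen, setting C7 as R (threo).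

Step 9
Reactants: 14 (1R,2R)-2-(4-bromo-2-methoxyphenoxy)-1-[4-(tert-butyldimethylsilyloxy)-3-methoxyphenyl]propan-1-ol
Product: 15 tert-butyl{(1R,2R)-2-(4-bromo-2-methoxyphenoxy)-1-[4-(tert-butyldimethylsilyloxy)-3-methoxyphenyl]propoxy}dimethylsilane
Conditions: TBSOTf, 2,6-lutidine, CH2Cl2, 0 °C
Reagents that add atoms: tert-butyldimethylsilyl trifluoromethanesulfonate (TBSOTf), CC(C)(C)[Si](C)(C)OS(=O)(=O)C(F)(F)F
Why: Silyl triflate silylation of a hindered secondary benzylic alcohol, which removes the only acidic proton before the lithiation.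

Step 10
Reactants: 15 tert-butyl{(1R,2R)-2-(4-bromo-2-methoxyphenoxy)-1-[4-(tert-butyldimethylsilyloxy)-3-methoxyphenyl]propoxy}dimethylsilane; 6 (3R,4R,5S)-5-[4-(tert-butyldimethylsilyloxy)-3-methoxyphenyl]-3,4-dimethyldihydrofuran-2(3H)-one
Product: 17 (3R,4R,5S)-2-{4-[(1R,2R)-1-(tert-butyldimethylsilyloxy)-1-[4-(tert-butyldimethylsilyloxy)-3-methoxyphenyl]propan-2-yloxy]-3-methoxyphenyl}-5-[4-(tert-butyldimethylsilyloxy)-3-methoxyphenyl]-3,4-dimethyltetrahydrofuran-2-ol (hemiketal; both C2 anomers; in equilibrium with the open hydroxy ketone), via aryllithium 16 (not isolated)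
Conditions: n-BuLi, THF, −78 °C; then 6, THF, −78 °C; aq. NH4Cl
Reagents that add atoms: none
Why: Bromine–lithium exchange followed by single addition of the aryllithium to the lactone, where the lithium hemiketal alkoxide should persist at −78 °C and block a second addition, while the silyl ethers and the C3, C4 and C5 centres are left alone.

Step 11
Reactants: 17 hemiketal (3R,4R,5S)-2-aryl-5-aryl-3,4-dimethyltetrahydrofuran-2-ol described in step 10
Product: 18 (2R,3R,4R,5S)-2-{4-[(1R,2R)-1-(tert-butyldimethylsilyloxy)-1-[4-(tert-butyldimethylsilyloxy)-3-methoxyphenyl]propan-2-yloxy]-3-methoxyphenyl}-5-[4-(tert-butyldimethylsilyloxy)-3-methoxyphenyl]-3,4-dimethyltetrahydrofuran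
Conditions: BF3·OEt2, Et3SiH, CH2Cl2, −78 °C
Reagents that add atoms: none
Why: Ionic hydrogenation of a cyclic hemiketal, in which BF3 ionises C2 to the oxocarbenium ion and the silane should deliver hydride by inside attack on the envelope with both methyls pseudo-equatorial, on the face opposite the C5 aryl and C4 methyl, so ring B ends trans to the C3 methyl and cis to ring A (C2 = R).

Step 12
Reactants: 18 tris-silyl ether described in step 11
Product: 19 target, (2R,3R,4R,5S)-2-{4-[(1R,2R)-1-hydroxy-1-(4-hydroxy-3-methoxyphenyl)propan-2-yloxy]-3-methoxyphenyl}-5-(4-hydroxy-3-methoxyphenyl)-3,4-dimethyltetrahydrofuran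
Conditions: nBu4NF, THF, 0 °C to rt; aq. NH4Cl
Reagents that add atoms: none
Why: Fluoride-mediated cleavage of the two aryl silyl ethers and the secondary benzylic silyl ether, a step that touches no stereocentre.

**Compound list**

1 | vanillin (4-hydroxy-3-methoxybenzaldehyde) | O=Cc1ccc(O)c(OC)c1 | starting material
2 | 4-(tert-butyldimethylsilyloxy)-3-methoxybenzaldehyde | O=Cc1ccc(O[Si](C)(C)C(C)(C)C)c(OC)c1 | intermediate
3 | (E)-crotonaldehyde | C/C=C/C=O | starting material
4 | (4R,5S)-5-[4-(tert-butyldimethylsilyloxy)-3-methoxyphenyl]-4-methyldihydrofuran-2(3H)-one | O=C1O[C@H](c2ccc(O[Si](C)(C)C(C)(C)C)c(OC)c2)[C@H](C)C1 | intermediate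
5 | lithium enolate of 4 (not isolated) | [Li]OC1=C[C@@H](C)[C@@H](c2ccc(O[Si](C)(C)C(C)(C)C)c(OC)c2)O1 | intermediate
6 | (3R,4R,5S)-5-[4-(tert-butyldimethylsilyloxy)-3-methoxyphenyl]-3,4-dimethyldihydrofuran-2(3H)-one | O=C1O[C@H](c2ccc(O[Si](C)(C)C(C)(C)C)c(OC)c2)[C@H](C)[C@H]1C | intermediate
7 | ethyl (S)-lactate | C[C@H](O)C(=O)OCC | starting material
8 | 4-bromo-2-methoxyphenol | COc1cc(Br)ccc1O | starting material
9 | ethyl (R)-2-(4-bromo-2-methoxyphenoxy)propanoate | CCOC(=O)[C@@H](C)Oc1ccc(Br)cc1OC | intermediate
10 | (R)-2-(4-bromo-2-methoxyphenoxy)-N-methoxy-N-methylpropanamide | CON(C)C(=O)[C@@H](C)Oc1ccc(Br)cc1OC | intermediate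
11 | (4-bromo-2-methoxyphenoxy)(tert-butyl)dimethylsilane | COc1cc(Br)ccc1O[Si](C)(C)C(C)(C)C | intermediate
12 | [4-(tert-butyldimethylsilyloxy)-3-methoxyphenyl]magnesium bromide (not isolated) | COc1cc([Mg]Br)ccc1O[Si](C)(C)C(C)(C)C | intermediate
13 | (R)-2-(4-bromo-2-methoxyphenoxy)-1-[4-(tert-butyldimethylsilyloxy)-3-methoxyphenyl]propan-1-one | COc1cc(C(=O)[C@@H](C)Oc2ccc(Br)cc2OC)ccc1O[Si](C)(C)C(C)(C)C | intermediate
14 | (1R,2R)-2-(4-bromo-2-methoxyphenoxy)-1-[4-(tert-butyldimethylsilyloxy)-3-methoxyphenyl]propan-1-ol | COc1cc([C@@H](O)[C@@H](C)Oc2ccc(Br)cc2OC)ccc1O[Si](C)(C)C(C)(C)C | intermediate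
15 | tert-butyl{(1R,2R)-2-(4-bromo-2-methoxyphenoxy)-1-[4-(tert-butyldimethylsilyloxy)-3-methoxyphenyl]propoxy}dimethylsilane | COc1cc([C@@H](O[Si](C)(C)C(C)(C)C)[C@@H](C)Oc2ccc(Br)cc2OC)ccc1O[Si](C)(C)C(C)(C)C | intermediate
16 | aryllithium from 15 (lithium in place of bromine; not isolated) | COc1cc([C@@H](O[Si](C)(C)C(C)(C)C)[C@@H](C)Oc2ccc([Li])cc2OC)ccc1O[Si](C)(C)C(C)(C)C | intermediate
17 | hemiketal, (3R,4R,5S)-2-(side-chain-bearing ring B aryl)-5-[4-(tert-butyldimethylsilyloxy)-3-methoxyphenyl]-3,4-dimethyltetrahydrofuran-2-ol, both C2 anomers | COc1cc([C@@H](O[Si](C)(C)C(C)(C)C)[C@@H](C)Oc2ccc(C3(O)O[C@H](c4ccc(O[Si](C)(C)C(C)(C)C)c(OC)c4)[C@H](C)[C@H]3C)cc2OC)ccc1O[Si](C)(C)C(C)(C)C | intermediate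
18 | (2R,3R,4R,5S)-tris(tert-butyldimethylsilyl) ether of the target | COc1cc([C@@H](O[Si](C)(C)C(C)(C)C)[C@@H](C)Oc2ccc([C@@H]3O[C@H](c4ccc(O[Si](C)(C)C(C)(C)C)c(OC)c4)[C@H](C)[C@H]3C)cc2OC)ccc1O[Si](C)(C)C(C)(C)C | intermediate
19 | target CNP0171079.2 | COc1cc([C@@H](O)[C@@H](C)Oc2ccc([C@@H]3O[C@H](c4ccc(O)c(OC)c4)[C@H](C)[C@H]3C)cc2OC)ccc1O | target

**Step count and risks**

Total step count: 12.
Longest linear sequence: 8 steps (steps 4, 5, 7, 8, 9, 10, 11 and 12, from 7 and 8).

Steps most likely to fail:

1. Step 2. The homoenolate may add too slowly to the electron-rich aldehyde, so that self-annulation of the enal takes over, and facial discrimination may be weak, eroding the cis preference or the enantiomeric purity. The fallback sets out from 2 and returns to the route at 4. Brown crotylboration of 2 with the (Z)-crotyldiisopinocampheylborane made from cis-2-butene (n-BuLi/KOtBu, then (−)-B-methoxydiisopinocampheylborane and BF3·OEt2, THF, −78 °C; NaBO3 work-up) should give, through the closed chair transition state, the syn homoallylic alcohol (1S,2R)-1-[4-(tert-butyldimethylsilyloxy)-3-methoxyphenyl]-2-methylbut-3-en-1-ol F1. Hydroboration of its vinyl group with 9-borabicyclo[3.3.1]nonane and NaBO3 oxidation should give (1S,2R)-1-[4-(tert-butyldimethylsilyloxy)-3-methoxyphenyl]-2-methylbutane-1,4-diol F2. Oxidation of the primary alcohol with 2,2,6,6-tetramethylpiperidin-1-oxyl and PhI(OAc)2 (lactol, then lactone) should then close 4.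

2. Step 11. Acid may open the ring at the C5–O1 benzylic bond and epimerise C5 toward the all-trans ring, the side-chain benzylic silyl ether may ionise and be reduced, or hydride may be delivered to the wrong face of C2. The fallback sets out from 17 and returns at 18. LiBH4 (THF, 0 °C) should reduce the open hydroxy ketone form of 17 to (1S,2R,3R)-1-[4-(tert-butyldimethylsilyloxy)-3-methoxyphenyl]-4-(side-chain-bearing ring B aryl)-2,3-dimethylbutane-1,4-diol F5, of which both C4 epimers serve. Catalytic camphor-10-sulfonic acid in CH2Cl2 over 4 Å molecular sieves at 0 °C should then ionise the carbinol next to ring B, whose para-alkoxy group gives the better stabilised benzylic cation, and the C5 hydroxyl closes O1–C2 (SN1-type cycloetherification). C5 keeps its configuration and ring B should settle trans to the C3 methyl, giving 18 with no hydride donor present; selective ionisation at the ring B carbinol over the ring A carbinol is the point this fallback depends on.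

3. Step 8. A competing chelated transition state may erode the threo selectivity, and base may epimerise C8 of the α-aryloxy ketone. The fallback sets out from 13 and returns at 14. Zn(BH4)2 (Et2O, −20 °C) should reduce 13 under chelation control, with zinc bridging the carbonyl and aryloxy oxygens, to the erythro alcohol (1S,2R)-2-(4-bromo-2-methoxyphenoxy)-1-[4-(tert-butyldimethylsilyloxy)-3-methoxyphenyl]propan-1-ol F3. Mitsunobu esterification with 4-nitrobenzoic acid (PPh3, DIAD, toluene) should invert C7 to the threo ester (1R,2R)-2-(4-bromo-2-methoxyphenoxy)-1-[4-(tert-butyldimethylsilyloxy)-3-methoxyphenyl]propyl 4-nitrobenzoate F4. iBu2AlH (CH2Cl2, −78 °C) should cleave the ester without touching the aryl silyl ether and give 14.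

**Further compounds**

F1 | step 2 | (1S,2R)-1-[4-(tert-butyldimethylsilyloxy)-3-methoxyphenyl]-2-methylbut-3-en-1-ol | O[C@H](c1ccc(O[Si](C)(C)C(C)(C)C)c(OC)c1)[C@H](C)C=C
F2 | step 2 | (1S,2R)-1-[4-(tert-butyldimethylsilyloxy)-3-methoxyphenyl]-2-methylbutane-1,4-diol | O[C@H](c1ccc(O[Si](C)(C)C(C)(C)C)c(OC)c1)[C@H](C)CCO
F3 | step 8 | (1S,2R)-2-(4-bromo-2-methoxyphenoxy)-1-[4-(tert-butyldimethylsilyloxy)-3-methoxyphenyl]propan-1-ol | COc1cc([C@H](O)[C@@H](C)Oc2ccc(Br)cc2OC)ccc1O[Si](C)(C)C(C)(C)C
F4 | step 8 | (1R,2R)-2-(4-bromo-2-methoxyphenoxy)-1-[4-(tert-butyldimethylsilyloxy)-3-methoxyphenyl]propyl 4-nitrobenzoate | COc1cc([C@@H](OC(=O)c3ccc(cc3)[N+](=O)[O-])[C@@H](C)Oc2ccc(Br)cc2OC)ccc1O[Si](C)(C)C(C)(C)C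
F5 | step 11 | (1S,2R,3R)-1-[4-(tert-butyldimethylsilyloxy)-3-methoxyphenyl]-4-{4-[(1R,2R)-1-(tert-butyldimethylsilyloxy)-1-[4-(tert-butyldimethylsilyloxy)-3-methoxyphenyl]propan-2-yloxy]-3-methoxyphenyl}-2,3-dimethylbutane-1,4-diol (both C4 epimers) | COc1cc([C@@H](O[Si](C)(C)C(C)(C)C)[C@@H](C)Oc2ccc(C(O)[C@H](C)[C@@H](C)[C@H](O)c3ccc(O[Si](C)(C)C(C)(C)C)c(OC)c3)cc2OC)ccc1O[Si](C)(C)C(C)(C)C
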